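**Plan**

1. Retrosynthesis, first cut: the C=C of the 2-alkyl-2-enal. The arms (eleven CH2 plus CH= on one side, ten CH2 on the other) and the two identical all-cis (2S,3S,6R)-2-methyl-6-alkylpiperidin-3-ol rings mark the target as the self-aldol condensation dimer of one C12 amino aldehyde.
2. Second cut, in that monomer (ring numbered N1, C2 methyl, C3 hydroxyl, C6 chain): C3–C4 and N1–C6. N1–C2(Me)–C3(OH) is an L-alaninal unit; C6 carries nitrogen and lies 1,4 to the carbinol carbon C3, so C4–C5–C6 is a ketone homoenolate. This pattern allows a formal [3+3] union of two acyclic pieces.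
3. Forward: 12-bromododecan-1-ol is benzylated, acylated with 3-bromopropanoyl chloride and ketalised. Its Grignard reagent alkylates the aluminoxy acetal of the L-alanine benzophenone-imine ester, and acid work-up closes the ring as a cyclic imine in the same flask.
4. Then: hydrogenation (C=N and benzyl ether), N-Boc protection, oxidation of the primary alcohol, aldol dimerisation and removal of Boc.
5. Stereochemistry: C2 from L-alanine; C3 by chelation-controlled (threo) addition; C6 by cis-hydrogenation of the cyclic imine; the E enal by thermodynamic control in the condensation.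

Key step: step 5

**Route**

Step 1
Reactants: 1 12-bromododecan-1-ol
Product: 2 benzyl 12-bromododecyl ether
Conditions: BnOC(=NH)CCl3, CF3SO3H (cat.), CH2Cl2–cyclohexane, 0 °C → rt
Reagents that add atoms: benzyl 2,2,2-trichloroacetimidate, N=C(OCc1ccccc1)C(Cl)(Cl)Cl
Why: Acid-catalysed O-benzylation with a trichloroacetimidate needs no base, so the primary bromide is untouched, and the benzyl ether should survive the Grignard, acid and hydride steps until it is removed by hydrogenolysis in step 6.

Step 2
Reactants: 2 benzyl 12-bromododecyl ether; 3 3-bromopropanoyl chloride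
Product: 5 15-(benzyloxy)-1-bromopentadecan-3-one, via Grignard reagent 4 (not isolated)
Conditions: Mg, THF, 40 °C; then added slowly to 3, Fe(acac)3 (3 mol %), THF, −78 °C
Reagents that add atoms: none
Why: Iron-catalysed acylation of an alkyl Grignard reagent with an acid chloride is much faster at −78 °C than addition to the ketone formed or attack on the alkyl bromide, so the three carbons that become C4–C6 of the ring are attached in one step.

Step 3
Reactants: 5 15-(benzyloxy)-1-bromopentadecan-3-one
Product: 6 2-[12-(benzyloxy)dodecyl]-2-(2-bromoethyl)-1,3-dioxolane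
Conditions: HOCH2CH2OH, TsOH·H2O (cat.), benzene, reflux, Dean–Stark trap
Reagents that add atoms: ethane-1,2-diol, OCCO
Why: Acid-catalysed ketalisation with azeotropic removal of water masks the ketone, so that the β-bromo ketone becomes a precursor of a stable ketone-homoenolate Grignard reagent.

Step 4
Reactants: 7 methyl L-alaninate hydrochloride
Product: 8 methyl (2S)-2-[(diphenylmethylidene)amino]propanoate
Conditions: Ph2C=NH, CH2Cl2, rt
Reagents that add atoms: benzophenone imine, N=C(c1ccccc1)c1ccccc1
Why: Transimination of the amino ester salt with benzophenone imine proceeds at room temperature without epimerisation and installs an N-substituent that later acts as chelating director and as an acid-labile mask.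

Step 5
Reactants: 6 2-[12-(benzyloxy)dodecyl]-2-(2-bromoethyl)-1,3-dioxolane; 8 methyl (2S)-2-[(diphenylmethylidene)amino]propanoate
Product: 13 (2S,3S)-6-[12-(benzyloxy)dodecyl]-2-methyl-2,3,4,5-tetrahydropyridin-3-ol, via ketal Grignard reagent 9 (not isolated), via aluminoxy acetal 10 (not isolated), via Schiff-base alcohol 11 (not isolated), via amino ketone 12 (not isolated)
Conditions: (a) 6, Mg, THF, 25 °C; (b) 8, iBu2AlH·iBu3Al (1:1, 1.1 equiv), CH2Cl2, −78 °C; then 9 (2.5 equiv), −78 °C → rt; (c) 2 M aq. HCl, THF, rt → 40 °C; then aq. NaOH to pH 10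
Reagents that add atoms: none
Why: iBu2AlH reduces ester 8 at −78 °C only as far as the aluminoxy acetal 10, held as a five-membered N→Al chelate by the imine nitrogen, so that no free, epimerisable α-amino aldehyde accumulates; Grignard reagent 9 then alkylates this masked aldehyde through the chelate (Cram-chelate model) from the face opposite the C2 methyl group, which forms C3–C4 and sets C3 as S (threo to C2). Aqueous HCl next removes both helpers, the diphenylmethylidene group and the dioxolane, and the freed δ-amino ketone 12 closes the piperidine by 6-exo-trig attack of nitrogen on the ketone carbon and loss of water, which forms N1–C6 as the cyclic imine. The closest known reaction types are the one-flask reduction–alkylation of N-diphenylmethylidene α-amino esters with Grignard reagents and the cyclocondensation of δ-amino ketones to 1-piperideines; together they amount to a formal [3+3] annulation of an alaninal unit with a ketone homoenolate. The only new stereocentre, C3, is controlled by C2 through the chelate. The step needs threo over erythro addition (secured by the chelating imine nitrogen), a single hydride delivery (secured by the stable tetrahedral aluminium intermediate at −78 °C) and N- over O-closure on the ketone (the five-membered hemiketal is reversible, whereas imine formation on basification is the sink).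

Step 6
Reactants: 13 (2S,3S)-6-[12-(benzyloxy)dodecyl]-2-methyl-2,3,4,5-tetrahydropyridin-3-ol
Product: 15 (2S,3S,6R)-6-(12-hydroxydodecyl)-2-methylpiperidin-3-ol, via O-benzyl piperidine 14 (not isolated)
Conditions: H2 (4 bar), Pd(OH)2/C, EtOH–AcOH (10:1), rt; then aq. K2CO3
Reagents that add atoms: none
Why: Heterogeneous hydrogenation of a 2,6-disubstituted cyclic imine should deliver hydrogen to the face opposite the C2 methyl and C3 hydroxyl groups, setting C6 as R (all-cis ring), and the same catalyst removes the benzyl ether by hydrogenolysis.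

Step 7
Reactants: 15 (2S,3S,6R)-6-(12-hydroxydodecyl)-2-methylpiperidin-3-ol
Product: 16 tert-butyl (2S,3S,6R)-3-hydroxy-6-(12-hydroxydodecyl)-2-methylpiperidine-1-carboxylate
Conditions: Boc2O, Et3N, MeOH, 45 °C
Reagents that add atoms: di-tert-butyl dicarbonate, CC(C)(C)OC(=O)OC(=O)OC(C)(C)C
Why: Carbamate formation with Boc2O is N-selective without an acylation catalyst (the alcohols do not react), the hindered nitrogen needing only gentle heating, and the carbamate shields the amine from oxidation and from enamine chemistry in steps 8 and 9.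

Step 8
Reactants: 16 tert-butyl (2S,3S,6R)-3-hydroxy-6-(12-hydroxydodecyl)-2-methylpiperidine-1-carboxylate
Product: 17 tert-butyl (2S,3S,6R)-3-hydroxy-2-methyl-6-(12-oxododecyl)piperidine-1-carboxylate
Conditions: TEMPO (10 mol %), PhI(OAc)2, CH2Cl2, rt
Reagents that add atoms: none
Why: Nitroxyl-catalysed oxidation with a hypervalent iodine co-oxidant oxidises primary alcohols much faster than the hindered secondary ring alcohol and stops at the aldehyde.

Step 9
Reactants: 17 tert-butyl (2S,3S,6R)-3-hydroxy-2-methyl-6-(12-oxododecyl)piperidine-1-carboxylate (two molecules)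
Product: 18 (2E)-2-{10-[(2R,5S,6S)-1-(tert-butoxycarbonyl)-5-hydroxy-6-methylpiperidin-2-yl]decyl}-14-[(2R,5S,6S)-1-(tert-butoxycarbonyl)-5-hydroxy-6-methylpiperidin-2-yl]tetradec-2-enal
Conditions: pyrrolidine (20 mol %), PhCO2H (20 mol %), toluene, 4 Å molecular sieves, rt → 40 °C
Reagents that add atoms: none
Why: Amine/acid-catalysed self-aldol condensation of a linear aldehyde (the enamine of one molecule adds to the iminium ion of a second, then the amine is eliminated) should give the 2-alkyl-2-enal, in the thermodynamically favoured E geometry with the β-chain trans to the formyl group, and the α-branched product condenses further only slowly.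

Step 10
Reactants: 18 the bis-Boc enal of step 9
Product: 19 (2E)-2-{10-[(2R,5S,6S)-5-hydroxy-6-methylpiperidin-2-yl]decyl}-14-[(2R,5S,6S)-5-hydroxy-6-methylpiperidin-2-yl]tetradec-2-enal (CNP0177491.1)
Conditions: CF3CO2H, CH2Cl2, 0 °C; then cold aq. NaHCO3
Reagents that add atoms: none
Why: Acidolysis of the two tert-butyl carbamates (loss of 2-methylpropene and CO2) should leave the trisubstituted enal and the secondary alcohols untouched, and a cold bicarbonate work-up frees the two hindered secondary amines.

**Compound list**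

1 | 12-bromododecan-1-ol | OCCCCCCCCCCCCBr | starting material
2 | benzyl 12-bromododecyl ether | BrCCCCCCCCCCCCOCc1ccccc1 | intermediate
3 | 3-bromopropanoyl chloride | O=C(Cl)CCBr | starting material
4 | [12-(benzyloxy)dodecyl]magnesium bromide | Br[Mg]CCCCCCCCCCCCOCc1ccccc1 | intermediate
5 | 15-(benzyloxy)-1-bromopentadecan-3-one | BrCCC(=O)CCCCCCCCCCCCOCc1ccccc1 | intermediate
6 | 2-[12-(benzyloxy)dodecyl]-2-(2-bromoethyl)-1,3-dioxolane | BrCCC1(CCCCCCCCCCCCOCc2ccccc2)OCCO1 | intermediate
7 | methyl L-alaninate hydrochloride | C[C@H](N)C(=O)OC.Cl | starting material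
8 | methyl (2S)-2-[(diphenylmethylidene)amino]propanoate | C[C@H](N=C(c1ccccc1)c1ccccc1)C(=O)OC | intermediate
9 | {2-[2-(12-(benzyloxy)dodecyl)-1,3-dioxolan-2-yl]ethyl}magnesium bromide | Br[Mg]CCC1(CCCCCCCCCCCCOCc2ccccc2)OCCO1 | intermediate
10 | diisobutyl{(2S)-2-[(diphenylmethylidene)amino]-1-methoxypropoxy}alumane (aluminoxy acetal) | C[C@H](N=C(c1ccccc1)c1ccccc1)C(OC)O[Al](CC(C)C)CC(C)C | intermediate
11 | (2S,3S)-5-{2-[12-(benzyloxy)dodecyl]-1,3-dioxolan-2-yl}-2-[(diphenylmethylidene)amino]pentan-3-ol | C[C@H](N=C(c1ccccc1)c1ccccc1)[C@@H](O)CCC1(CCCCCCCCCCCCOCc2ccccc2)OCCO1 | intermediate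
12 | (2S,3S)-2-amino-18-(benzyloxy)-3-hydroxyoctadecan-6-one | C[C@H](N)[C@@H](O)CCC(=O)CCCCCCCCCCCCOCc1ccccc1 | intermediate
13 | (2S,3S)-6-[12-(benzyloxy)dodecyl]-2-methyl-2,3,4,5-tetrahydropyridin-3-ol | C[C@@H]1N=C(CCCCCCCCCCCCOCc2ccccc2)CC[C@@H]1O | intermediate
14 | (2S,3S,6R)-6-[12-(benzyloxy)dodecyl]-2-methylpiperidin-3-ol | C[C@@H]1N[C@H](CCCCCCCCCCCCOCc2ccccc2)CC[C@@H]1O | intermediate
15 | (2S,3S,6R)-6-(12-hydroxydodecyl)-2-methylpiperidin-3-ol | C[C@@H]1N[C@H](CCCCCCCCCCCCO)CC[C@@H]1O | intermediate
16 | tert-butyl (2S,3S,6R)-3-hydroxy-6-(12-hydroxydodecyl)-2-methylpiperidine-1-carboxylate | C[C@@H]1N(C(=O)OC(C)(C)C)[C@H](CCCCCCCCCCCCO)CC[C@@H]1O | intermediate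
17 | tert-butyl (2S,3S,6R)-3-hydroxy-2-methyl-6-(12-oxododecyl)piperidine-1-carboxylate | C[C@@H]1N(C(=O)OC(C)(C)C)[C@H](CCCCCCCCCCCC=O)CC[C@@H]1O | intermediate
18 | (2E)-2-{10-[(2R,5S,6S)-1-(tert-butoxycarbonyl)-5-hydroxy-6-methylpiperidin-2-yl]decyl}-14-[(2R,5S,6S)-1-(tert-butoxycarbonyl)-5-hydroxy-6-methylpiperidin-2-yl]tetradec-2-enal | C[C@@H]1N(C(=O)OC(C)(C)C)[C@H](CCCCCCCCCCC/C=C(/C=O)CCCCCCCCCC[C@@H]2CC[C@H](O)[C@H](C)N2C(=O)OC(C)(C)C)CC[C@@H]1O | intermediate
19 | (2E)-2-{10-[(2R,5S,6S)-5-hydroxy-6-methylpiperidin-2-yl]decyl}-14-[(2R,5S,6S)-5-hydroxy-6-methylpiperidin-2-yl]tetradec-2-enal | C[C@@H]1N[C@H](CCCCCCCCCCC/C=C(/C=O)CCCCCCCCCC[C@@H]2CC[C@H](O)[C@H](C)N2)CC[C@@H]1O | target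

**Step count**

Total: 10 steps. Longest linear sequence: 9 steps (steps 1, 2, 3, 5, 6, 7, 8, 9, 10 from 12-bromododecan-1-ol).

**Steps most likely to fail**

Step 5. What may go wrong: poor facial selectivity in the Grignard addition to the chelated aluminoxy acetal; over-reduction of the ester; decomposition of the β-ketal Grignard reagent before it adds; incomplete hydrolysis of the dioxolane. The fallback sets out from bromo ketal 6 (as Grignard reagent 9) and amino ester salt 7, and sets C3 by hydride reduction instead of by C–C bond formation. Salt 7 is N,N-dibenzylated (BnBr, K2CO3, MeCN, 60 °C) to methyl N,N-dibenzyl-L-alaninate F1. Me(MeO)NH·HCl with iPrMgCl (THF, −20 °C) converts it into (2S)-2-(dibenzylamino)-N-methoxy-N-methylpropanamide F2. Reagent 9 adds once to F2 (THF, 0 °C) to give (2S)-5-{2-[12-(benzyloxy)dodecyl]-1,3-dioxolan-2-yl}-2-(dibenzylamino)pentan-3-one F3. NaBH4 in MeOH at −20 °C should reduce F3 under Felkin–Anh (non-chelation) control to the syn alcohol (2S,3S)-5-{2-[12-(benzyloxy)dodecyl]-1,3-dioxolan-2-yl}-2-(dibenzylamino)pentan-3-ol F4. H2 over Pd(OH)2/C in EtOH–aqueous HCl then removes the three benzyl groups and the dioxolane, the amino ketone cyclises and the imine is hydrogenated in the same flask. The route is rejoined at diol 15.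

Step 9. What may go wrong: oligomerisation by continued condensation of the enal with further aldehyde; incomplete dehydration of the aldol stage; erosion of the alkene geometry. The fallback sets out from aldehyde 17 and builds the enal by olefin metathesis instead of carbonyl condensation. One portion of 17 is α-methylenated (aqueous CH2O, pyrrolidine/propanoic acid cat., iPrOH, 45 °C) to tert-butyl (2S,3S,6R)-6-(11-formyldodec-11-en-1-yl)-3-hydroxy-2-methylpiperidine-1-carboxylate F5. A second portion is converted by Wittig methylenation (Ph3P=CH2, THF, −78 → 0 °C) into tert-butyl (2S,3S,6R)-3-hydroxy-2-methyl-6-(tridec-12-en-1-yl)piperidine-1-carboxylate F6. Cross-metathesis of F5 with F6 (second-generation Hoveyda–Grubbs catalyst, CH2Cl2, 40 °C, loss of ethene) should give the E trisubstituted enal. The route is rejoined at 18.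

Step 2. What may go wrong: dehydrobromination of the acid chloride or of the β-bromo ketone by the basic Grignard reagent; double addition to the ketone. The fallback sets out from ether 2 (as Grignard reagent 4) and never handles a free β-bromo ketone. Addition of 4 to acrolein (THF, −78 °C) gives 15-(benzyloxy)pentadec-1-en-3-ol F7. MnO2 (CH2Cl2, rt) oxidises it to 15-(benzyloxy)pentadec-1-en-3-one F8. Me3SiBr with ethane-1,2-diol (CH2Cl2, 0 °C → rt) then adds HBr to the enone and ketalises in one flask. The route is rejoined at bromo ketal 6.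

**Further compounds**

F1 | step 5 | methyl N,N-dibenzyl-L-alaninate | C[C@H](N(Cc1ccccc1)Cc1ccccc1)C(=O)OC
F2 | step 5 | (2S)-2-(dibenzylamino)-N-methoxy-N-methylpropanamide | C[C@H](N(Cc1ccccc1)Cc1ccccc1)C(=O)N(C)OC
F3 | step 5 | (2S)-5-{2-[12-(benzyloxy)dodecyl]-1,3-dioxolan-2-yl}-2-(dibenzylamino)pentan-3-one | C[C@H](N(Cc1ccccc1)Cc1ccccc1)C(=O)CCC1(CCCCCCCCCCCCOCc2ccccc2)OCCO1
F4 | step 5 | (2S,3S)-5-{2-[12-(benzyloxy)dodecyl]-1,3-dioxolan-2-yl}-2-(dibenzylamino)pentan-3-ol | C[C@H](N(Cc1ccccc1)Cc1ccccc1)[C@@H](O)CCC1(CCCCCCCCCCCCOCc2ccccc2)OCCO1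
F5 | step 9 | tert-butyl (2S,3S,6R)-6-(11-formyldodec-11-en-1-yl)-3-hydroxy-2-methylpiperidine-1-carboxylate | C[C@@H]1N(C(=O)OC(C)(C)C)[C@H](CCCCCCCCCCC(=C)C=O)CC[C@@H]1O
F6 | step 9 | tert-butyl (2S,3S,6R)-3-hydroxy-2-methyl-6-(tridec-12-en-1-yl)piperidine-1-carboxylate | C[C@@H]1N(C(=O)OC(C)(C)C)[C@H](CCCCCCCCCCCC=C)CC[C@@H]1O
F7 | step 2 | 15-(benzyloxy)pentadec-1-en-3-ol | C=CC(O)CCCCCCCCCCCCOCc1ccccc1
F8 | step 2 | 15-(benzyloxy)pentadec-1-en-3-one | C=CC(=O)CCCCCCCCCCCCOCc1ccccc1
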